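The synthesis rests on cutting the oxepane between its oxygen and the fully substituted C3: the seven-membered ether (O–C3–C2–C1–C14–C15–C16) is traced back to a trans-fused cyclohexanone in which C16 is the carbonyl carbon. One Baeyer–Villiger oxidation inserts oxygen into the C3–C16 bond with retention at C3, expanding the six-membered carbocycle to the oxepanone and turning an all-carbon quaternary stereocentre, set by enolate alkylation, into the tertiary ether carbon. The precursor is a tricyclic decalone (ring C, ketone ring, tetrahydrofuran bridging C2 and C9) that carries C4 and C8 as protected hydroxymethyl arms and the less stable, axial C15 methyl group.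

Key step: step 17

Numbering used throughout: C1–C10 carbocycle with the ether bridge C2–O–C9; ring C = C1, C10, C11, C12, C13, C14; oxepane = C3–O–C16–C15–C14–C1–C2; C4 carries the acetate, C7 the methylene, C11 the hydroxyoctanoate. TBS = tert-butyldimethylsilyl, TIPS = triisopropylsilyl, Bn = benzyl.

Remark (correction to the precursor design): in the chair trans-decalone the C15 methyl group required by the target is axial and syn to the axial C4 arm on C3, so it is the less stable epimer. It therefore cannot be set by equilibration next to the ketone; it is installed last, by kinetic protonation, and oxidised under buffered conditions.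

Assumption: (S)-5-(hydroxymethyl)furan-2(5H)-one (1) and (R)-2-hydroxyoctanoic acid (34) are bought as single enantiomers. Where a SMILES string leaves a stereocentre open, the compound is carried as a mixture that converges in a later step.

Step 1
Reactants: 1 (S)-5-(hydroxymethyl)furan-2(5H)-one
Product: 2 (S)-5-[(TBS-oxy)methyl]furan-2(5H)-one
Conditions: TBSCl, imidazole, CH2Cl2, 0 °C → rt
Reagents that add atoms: tert-butyldimethylsilyl chloride, CC(C)(C)[Si](C)(C)Cl
Why: Standard silylation of the primary alcohol leaves the butenolide untouched and gives a C8–O group that lasts until step 24.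

Step 2
Reactants: 3 3-methylbut-2-enal
Product: 4 (E)-3-methylbuta-1,3-dien-1-yl acetate
Conditions: isopropenyl acetate, TsOH·H2O (cat.), Cu(OAc)2 (cat.), 95 °C, acetone distilled off
Reagents that add atoms: isopropenyl acetate, CC(=C)OC(C)=O
Why: Acid-catalysed enol acetylation (acyl transfer from isopropenyl acetate) of the enal gives the conjugated (E)-dienyl acetate.

Step 3
Reactants: 2 silyloxymethyl butenolide; 4 dienyl acetate
Product: 5 Diels–Alder lactone
Conditions: toluene, BHT (cat.), 150 °C, sealed tube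
Reagents that add atoms: none
Why: Thermal Diels–Alder reaction in which the 1-acetoxy and 3-methyl groups both direct C14 to the α-carbon (C1) and C11 to the β-carbon (C10) of the butenolide; the diene adds anti to the C9 arm, so H1 and H10 become cis and syn to C8, and the C14 configuration (endo expected) is irrelevant because it is removed in step 9.

Step 4
Reactants: 5 Diels–Alder lactone
Product: 6 C11 allylic alcohols
Conditions: SeO2 (0.5 equiv), t-BuOOH, CH2Cl2, rt
Reagents that add atoms: tert-butyl hydroperoxide, CC(C)(C)OO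
Why: Allylic hydroxylation by SeO2 (ene reaction then [2,3]-shift) takes place next to the more substituted alkene carbon at the ring CH2 (C11) and not at the methyl group; the C11 configuration is not needed here.

Step 5
Reactants: 6 C11 allylic alcohols
Product: 7 C11 enone
Conditions: Dess–Martin periodinane, NaHCO3, CH2Cl2, 0 °C → rt
Reagents that add atoms: none
Why: Dess–Martin oxidation converts both alcohol epimers into the single enone under neutral conditions that spare the β-acyloxy ketone and the allylic acetate.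

Step 6
Reactants: 7 C11 enone
Product: 8 C11 alcohol with OH cis to C9
Conditions: NaBH4, CeCl3·7H2O, MeOH, –78 °C
Reagents that add atoms: none
Why: Luche 1,2-reduction in which hydride attacks the carbonyl from the convex face of the cis-fused bicycle, anti to the C10–C9 bond, so the hydroxyl ends cis to C9 as in the target.

Step 7
Reactants: 8 C11 alcohol
Product: 9 C11 TIPS ether
Conditions: iPr3SiOTf, 2,6-lutidine, CH2Cl2, 0 °C
Reagents that add atoms: triisopropylsilyl trifluoromethanesulfonate, CC(C)[Si](C(C)C)(C(C)C)OS(=O)(=O)C(F)(F)F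
Why: Silylation of the hindered allylic alcohol with the silyl triflate gives a bulky, acid-tolerant ether that shields the concave face and lasts until step 28.

Step 8
Reactants: 9 C11 TIPS ether
Product: 10 saturated lactone with the C12 methyl group cis to O11
Conditions: H2 (5 bar), 5% Rh/Al2O3, EtOAc, rt
Reagents that add atoms: none
Why: Heterogeneous hydrogenation delivers hydrogen to the convex face, opposite the 11-silyloxy group, the 14-acetate and the lactone bridge, which sets C12; rhodium is chosen to avoid allylic C–O hydrogenolysis.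

Step 9
Reactants: 10 saturated lactone
Product: 11 α,β-unsaturated lactone (C1=C14)
Conditions: DBU, CH2Cl2, 0 °C
Reagents that add atoms: none
Why: E1cB loss of the β-acetoxy group gives the conjugated C1=C14 alkene, and the mild amine base at low temperature should not move the double bond into the lactone ring.

Step 10
Reactants: 11 α,β-unsaturated lactone
Product: 12 sulfone lactone
Conditions: PhSO2CH3, n-BuLi, THF/DMPU, –78 °C; then 11, –78 → –40 °C; AcOH, –78 °C
Reagents that add atoms: methyl phenyl sulfone, CS(=O)(=O)c1ccccc1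
Why: Conjugate (Michael) addition of the α-sulfonyl carbanion at C14 from the convex face, opposite O11, the C12 methyl group and the lactone bridge, followed by protonation of the lactone enolate away from the axial 11-silyloxy group, should give the cis-fused lactone with C15 trans to C2.

Step 11
Reactants: 12 sulfone lactone
Product: 13 lactol acetate
Conditions: iBu2AlH, CH2Cl2, –78 °C; then pyridine, DMAP, Ac2O, –78 → –20 °C
Reagents that add atoms: acetic anhydride, CC(=O)OC(C)=O
Why: Reductive acetylation (half-reduction, then O-acetylation of the aluminium lactolate in the same flask) stops at the aldehyde oxidation state without ring opening, and sulfone and silyl ethers are inert.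

Step 12
Reactants: 14 methyl 3-(benzyloxy)propanoate
Product: 15 ketene silyl acetal
Conditions: LDA, Me3SiCl, THF, –78 °C
Reagents that add atoms: chlorotrimethylsilane, C[Si](C)(C)Cl
Why: Kinetic ester enolisation with the silyl chloride present traps the enolate on oxygen before benzyl oxide can be lost.

Step 13
Reactants: 13 lactol acetate; 15 ketene silyl acetal
Product: 16 C-glycoside ester
Conditions: BF3·OEt2, CH2Cl2, –78 °C
Reagents that add atoms: none
Why: Mukaiyama-type addition to the cyclic oxocarbenium ion occurs at C2 from the convex face, anti to the C1–C14 bond, so H2 is trans to H1 and C3 is cis to the C8 arm; C3 forms as a mixture that is erased in step 15.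

Step 14
Reactants: 16 C-glycoside ester
Product: 18 C15-methylated keto sulfone, via lithium enolate of the cyclised keto sulfone 17 (not isolated)
Conditions: LDA (2.2 equiv), THF, –78 → –20 °C; then MeI, DMPU, –20 °C → rt
Reagents that add atoms: iodomethane, CI
Why: Intramolecular Claisen-type acylation of the kinetically formed α-sulfonyl carbanion by the ester closes the six-membered ketone ring, the β-keto sulfone enolate being the thermodynamic sink, and C-methylation of that enolate in the same flask makes C15 quaternary; neither new centre needs control.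

Step 15
Reactants: 18 C15-methylated keto sulfone
Product: 19 α-sulfonyl ketone with quaternary C3
Conditions: LDA, THF, –78 → –40 °C; then MeI, DMPU, –78 → –30 °C
Reagents that add atoms: iodomethane, CI
Why: Enolate alkylation at the only α-hydrogen (C3): whichever C15 substituent is axial shields the upper face (1,3-diaxial), helped by the C8 arm, so iodomethane enters from the lower face and the benzyloxymethyl group (C4) becomes axial as required, while the cold lithium enolate should not lose benzyl oxide.

Step 16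
Reactants: 19 α-sulfonyl ketone
Product: 20 tricyclic trans-decalone (key-step precursor)
Conditions: SmI2, THF/MeOH, –78 °C; pH 7 buffer at –78 °C
Reagents that add atoms: none
Why: Reductive desulfonylation of the α-sulfonyl ketone gives the samarium enolate, which methanol protonates at low temperature from the face opposite the axial C4 arm (kinetic ketonisation), so the C15 methyl group ends axial as the target requires.

Step 17
Reactants: 20 tricyclic trans-decalone
Product: 21 tricyclic oxepan-2-one
Conditions: CF3CO3H [(CF3CO)2O, urea·H2O2], Na2HPO4, CH2Cl2, 0 °C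
Reagents that add atoms: trifluoroperacetic acid, OOC(=O)C(F)(F)F
Why: The peracid adds to the C16 carbonyl, and in the Criegee adduct the C3–C16 bond antiperiplanar to the O–O bond shifts from carbon to oxygen as trifluoroacetate leaves; the closest known reaction type is the Baeyer–Villiger oxidation of an α,α-disubstituted cyclohexanone. The seven-membered ring is not closed by cyclisation but by one-atom ring expansion of the six-membered ketone ring through this 1,2-shift. C3 becomes the tertiary ether carbon with retention, so its configuration is controlled entirely by the quaternary centre set in step 15. The selectivity needed is migration of C3 in preference to C15: C3 is fully substituted and C15 only secondary, but the β-oxygen atoms on C2 and C4 lower the aptitude of C3, which is why C4 is carried as an ether and not at a higher oxidation state. The phosphate buffer at 0 °C is meant to prevent acid-catalysed epimerisation of the axial C15 methyl group and loss of the silyl ethers.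

Step 18
Reactants: 21 tricyclic oxepan-2-one
Product: 22 16-acetoxy oxepane
Conditions: iBu2AlH, CH2Cl2, –78 °C; then pyridine, DMAP, Ac2O, –78 → –20 °C
Reagents that add atoms: acetic anhydride, CC(=O)OC(C)=O
Why: Reductive acetylation as in step 11 traps the seven-membered lactol as its acetate and prevents opening to the hydroxy aldehyde.

Step 19
Reactants: 22 16-acetoxy oxepane
Product: 23 tricyclic oxepane
Conditions: Et3SiH, BF3·OEt2, CH2Cl2, –78 → –40 °C
Reagents that add atoms: none
Why: Ionisation to the cyclic oxocarbenium ion and hydride transfer from the silane (ionic reduction of a lactol acetate) gives the C16 methylene without touching any stereocentre.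

Step 20
Reactants: 23 tricyclic oxepane
Product: 24 C4 primary alcohol
Conditions: H2 (1 bar), Pd(OH)2/C, EtOAc, rt
Reagents that add atoms: none
Why: Hydrogenolysis of the benzyl ether frees the C4 alcohol before any alkene is present, and both silyl ethers stay.

Step 21
Reactants: 24 C4 primary alcohol
Product: 25 C4 aldehyde
Conditions: Dess–Martin periodinane, NaHCO3, CH2Cl2, rt
Reagents that add atoms: none
Why: Dess–Martin oxidation gives an α-alkoxy aldehyde that cannot epimerise because C3 is quaternary.

Step 22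
Reactants: 25 C4 aldehyde
Product: 26 (4S)-homoallylic alcohol
Conditions: MgBr2·OEt2, CH2Cl2, –20 °C; then allylSnBu3, –78 → 0 °C
Reagents that add atoms: allyltributylstannane, C=CC[Sn](CCCC)(CCCC)CCCC
Why: Chelation-controlled allylation in which magnesium bridges the aldehyde oxygen and the oxepane oxygen on C3, so the stannane attacks the carbonyl face flanked by the C3 methyl group and not by ring carbon C2, which gives the 4S alcohol.

Step 23
Reactants: 26 (4S)-homoallylic alcohol
Product: 27 (4S)-acetate
Conditions: Ac2O, Et3N, DMAP, CH2Cl2, rt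
Reagents that add atoms: acetic anhydride, CC(=O)OC(C)=O
Why: DMAP-catalysed acylation of the hindered secondary alcohol installs the C4 acetate of the target, which also protects this oxygen.

Step 24
Reactants: 27 (4S)-acetate
Product: 28 C8 primary alcohol
Conditions: HF·pyridine, pyridine, THF, 0 °C
Reagents that add atoms: none
Why: Buffered HF·pyridine cleaves the unhindered primary TBS ether much faster than the hindered secondary TIPS ether and leaves acetate and alkene alone.

Step 25
Reactants: 28 C8 primary alcohol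
Product: 30 allylsilane diene, via primary triflate 29 (not isolated)
Conditions: Tf2O, 2,6-lutidine, CH2Cl2, –78 °C; then CH2=C(CH2SiMe3)MgBr (from the bromide and Mg), CuI (20 mol %), THF, –40 → –20 °C
Reagents that add atoms: 2-bromo-3-(trimethylsilyl)prop-1-ene, C=C(Br)C[Si](C)(C)C
Why: Copper-catalysed SN2 coupling of the primary triflate with the alkenyl Grignard reagent at low temperature (Kochi-type coupling) should outrun attack on the hindered acetate and forms the C7–C8 bond with the allylsilane in place.

Step 26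
Reactants: 30 allylsilane diene
Product: 31 tetracyclic oxonene allylsilane
Conditions: second-generation Grubbs catalyst (10 mol %), CH2Cl2 (1 mM), 40 °C
Reagents that add atoms: none
Why: Ring-closing metathesis in which the carbene formed at the terminal alkene closes onto the 1,1-disubstituted alkene; the cis-2,9-disubstituted tetrahydrofuran holds both arms on one face, and the nine-membered ring forms with an endocyclic trisubstituted C6=C7 alkene, as known for methallyl analogues on such bridged ethers.

Step 27
Reactants: 31 tetracyclic oxonene allylsilane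
Product: 32 7-methylene tetracycle
Conditions: CF3CO2H, CH2Cl2, –20 → 0 °C
Reagents that add atoms: none
Why: Protodesilylation of the allylsilane (SE2'): protonation at C6 gives the β-silyl-stabilised C7 cation, which loses silicon to give the exocyclic C7 methylene regiospecifically and much faster than acid isomerisation of the product.

Step 28
Reactants: 32 7-methylene tetracycle
Product: 33 C11 alcohol
Conditions: Bu4NF, AcOH, THF, rt → 40 °C
Reagents that add atoms: none
Why: Fluoride cleaves the secondary TIPS ether, and buffering with acetic acid keeps the C4 acetate in place.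

Step 29
Reactants: 34 (R)-2-hydroxyoctanoic acid
Product: 36 (R)-2-(TBS-oxy)octanoic acid, via bis-silylated hydroxy acid 35 (not isolated)
Conditions: TBSCl, imidazole, DMF, rt; then K2CO3, MeOH/THF/H2O, rt; acidify to pH 4
Reagents that add atoms: tert-butyldimethylsilyl chloride, CC(C)(C)[Si](C)(C)Cl
Why: Bis-silylation followed by selective hydrolysis of the labile silyl ester gives the O-protected acid without touching the stereocentre.

Step 30
Reactants: 33 C11 alcohol; 36 (R)-2-(TBS-oxy)octanoic acid
Product: 38 O-silylated target, via mixed anhydride 37 (not isolated)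
Conditions: 2,4,6-Cl3C6H2COCl, Et3N, THF, rt; then 33, DMAP, toluene, rt → 40 °C
Reagents that add atoms: none
Why: Yamaguchi esterification through the mixed anhydride acylates the hindered secondary C11 alcohol, and the α-silyloxy group prevents self-condensation of the acid.

Step 31
Reactants: 38 O-silylated target
Product: 39 target CNP0132024.3
Conditions: HF·pyridine, pyridine, THF, 0 °C → rt
Reagents that add atoms: none
Why: Buffered fluoride removes the TBS ether of the α-hydroxy ester and leaves both esters, the ethers and the exocyclic alkene intact.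

Compound list

1 | (S)-5-(hydroxymethyl)furan-2(5H)-one | O=C1C=C[C@@H](CO)O1 | starting material
2 | (S)-5-[(TBS-oxy)methyl]furan-2(5H)-one | O=C1C=C[C@@H](CO[Si](C)(C)C(C)(C)C)O1 | intermediate
3 | 3-methylbut-2-enal | CC(C)=CC=O | starting material
4 | (E)-3-methylbuta-1,3-dien-1-yl acetate | CC(=O)O/C=C/C(C)=C | intermediate
5 | Diels–Alder lactone: 7-acetoxy-5-methyl-3-(TBS-oxymethyl)-3a,4,7,7a-tetrahydroisobenzofuran-1(3H)-one; C2 is the lactone carbonyl, H1 and H10 cis and syn to the C9 arm, C12=C13, 14-OAc cis to C2 | O=C1O[C@H](CO[Si](C)(C)C(C)(C)C)[C@H]2CC(C)=C[C@@H](OC(C)=O)[C@@H]12 | intermediate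
6 | 11-hydroxy derivative of 5 (C11 epimers) | O=C1O[C@H](CO[Si](C)(C)C(C)(C)C)[C@H]2C(O)C(C)=C[C@@H](OC(C)=O)[C@@H]12 | intermediate
7 | C11 enone (C11=O, C12=C13) | O=C1O[C@H](CO[Si](C)(C)C(C)(C)C)[C@H]2C(=O)C(C)=C[C@@H](OC(C)=O)[C@@H]12 | intermediate
8 | C11 allylic alcohol, OH cis to C9 | O=C1O[C@H](CO[Si](C)(C)C(C)(C)C)[C@H]2[C@@H](O)C(C)=C[C@@H](OC(C)=O)[C@@H]12 | intermediate
9 | C11 TIPS ether of 8 | O=C1O[C@H](CO[Si](C)(C)C(C)(C)C)[C@H]2[C@@H](O[Si](C(C)C)(C(C)C)C(C)C)C(C)=C[C@@H](OC(C)=O)[C@@H]12 | intermediate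
10 | saturated lactone, C12 methyl cis to O11 | O=C1O[C@H](CO[Si](C)(C)C(C)(C)C)[C@H]2[C@@H](O[Si](C(C)C)(C(C)C)C(C)C)[C@@H](C)C[C@@H](OC(C)=O)[C@@H]12 | intermediate
11 | α,β-unsaturated lactone (C1=C14) | O=C1O[C@H](CO[Si](C)(C)C(C)(C)C)[C@H]2[C@@H](O[Si](C(C)C)(C(C)C)C(C)C)[C@@H](C)CC=C12 | intermediate
12 | sulfone lactone: C14 carries CH2SO2Ph trans to C2, lactone cis-fused | O=C1O[C@H](CO[Si](C)(C)C(C)(C)C)[C@H]2[C@@H](O[Si](C(C)C)(C(C)C)C(C)C)[C@@H](C)C[C@H](CS(=O)(=O)c3ccccc3)[C@@H]12 | intermediate
13 | lactol acetate (C2 anomers) | CC(=O)OC1O[C@H](CO[Si](C)(C)C(C)(C)C)[C@H]2[C@@H](O[Si](C(C)C)(C(C)C)C(C)C)[C@@H](C)C[C@H](CS(=O)(=O)c3ccccc3)[C@@H]12 | intermediate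
14 | methyl 3-(benzyloxy)propanoate | COC(=O)CCOCc1ccccc1 | starting material
15 | [3-(benzyloxy)-1-methoxyprop-1-en-1-yl]oxy(trimethyl)silane | COC(=CCOCc1ccccc1)O[Si](C)(C)C | intermediate
16 | C-glycoside ester: methyl 3-(benzyloxy)-2-(C2-tetrahydrofuranyl)propanoate, H2 trans to H1, C3 cis to the C8 arm (C3 epimers) | COC(=O)C(COCc4ccccc4)[C@@H]1O[C@H](CO[Si](C)(C)C(C)(C)C)[C@H]2[C@@H](O[Si](C(C)C)(C(C)C)C(C)C)[C@@H](C)C[C@H](CS(=O)(=O)c3ccccc3)[C@@H]12 | intermediate
17 | tricyclic β-keto sulfone, formed as its lithium enolate (C3 epimers) | c1ccccc1COCC1C(=O)C(S(=O)(=O)c4ccccc4)[C@H]2C[C@H](C)[C@H](O[Si](C(C)C)(C(C)C)C(C)C)[C@H]3[C@@H]2[C@H]1O[C@@H]3CO[Si](C)(C)C(C)(C)C | intermediate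
18 | 15-methyl-15-(phenylsulfonyl) ketone (C3 and C15 epimers) | c1ccccc1COCC1C(=O)C(C)(S(=O)(=O)c4ccccc4)[C@H]2C[C@H](C)[C@H](O[Si](C(C)C)(C(C)C)C(C)C)[C@H]3[C@@H]2[C@H]1O[C@@H]3CO[Si](C)(C)C(C)(C)C | intermediate
19 | α-sulfonyl ketone with quaternary C3 (CH2OBn axial, CH3 equatorial; C15 epimers) | c1ccccc1COC[C@@]1(C)C(=O)C(C)(S(=O)(=O)c4ccccc4)[C@H]2C[C@H](C)[C@H](O[Si](C(C)C)(C(C)C)C(C)C)[C@H]3[C@@H]2[C@H]1O[C@@H]3CO[Si](C)(C)C(C)(C)C | intermediate
20 | tricyclic trans-decalone with fused tetrahydrofuran and C16 ketone: C3 (CH3, CH2OBn), axial 15-CH3, 11-OTIPS, C8 OTBS | c1ccccc1COC[C@@]1(C)C(=O)[C@@H](C)[C@H]2C[C@H](C)[C@H](O[Si](C(C)C)(C(C)C)C(C)C)[C@H]3[C@@H]2[C@H]1O[C@@H]3CO[Si](C)(C)C(C)(C)C | intermediate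
21 | tricyclic oxepan-2-one with C3 as tertiary ether carbon | c1ccccc1COC[C@@]1(C)OC(=O)[C@@H](C)[C@H]2C[C@H](C)[C@H](O[Si](C(C)C)(C(C)C)C(C)C)[C@H]3[C@@H]2[C@H]1O[C@@H]3CO[Si](C)(C)C(C)(C)C | intermediate
22 | 16-acetoxy oxepane (C16 anomers) | c1ccccc1COC[C@@]1(C)OC(OC(C)=O)[C@@H](C)[C@H]2C[C@H](C)[C@H](O[Si](C(C)C)(C(C)C)C(C)C)[C@H]3[C@@H]2[C@H]1O[C@@H]3CO[Si](C)(C)C(C)(C)C | intermediate
23 | tricyclic oxepane with C4 OBn | c1ccccc1COC[C@@]1(C)OC[C@@H](C)[C@H]2C[C@H](C)[C@H](O[Si](C(C)C)(C(C)C)C(C)C)[C@H]3[C@@H]2[C@H]1O[C@@H]3CO[Si](C)(C)C(C)(C)C | intermediate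
24 | C4 primary alcohol | OC[C@@]1(C)OC[C@@H](C)[C@H]2C[C@H](C)[C@H](O[Si](C(C)C)(C(C)C)C(C)C)[C@H]3[C@@H]2[C@H]1O[C@@H]3CO[Si](C)(C)C(C)(C)C | intermediate
25 | C4 aldehyde | O=C[C@@]1(C)OC[C@@H](C)[C@H]2C[C@H](C)[C@H](O[Si](C(C)C)(C(C)C)C(C)C)[C@H]3[C@@H]2[C@H]1O[C@@H]3CO[Si](C)(C)C(C)(C)C | intermediate
26 | (4S)-homoallylic alcohol | C=CC[C@H](O)[C@@]1(C)OC[C@@H](C)[C@H]2C[C@H](C)[C@H](O[Si](C(C)C)(C(C)C)C(C)C)[C@H]3[C@@H]2[C@H]1O[C@@H]3CO[Si](C)(C)C(C)(C)C | intermediate
27 | (4S)-acetate | C=CC[C@H](OC(C)=O)[C@@]1(C)OC[C@@H](C)[C@H]2C[C@H](C)[C@H](O[Si](C(C)C)(C(C)C)C(C)C)[C@H]3[C@@H]2[C@H]1O[C@@H]3CO[Si](C)(C)C(C)(C)C | intermediate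
28 | C8 primary alcohol | C=CC[C@H](OC(C)=O)[C@@]1(C)OC[C@@H](C)[C@H]2C[C@H](C)[C@H](O[Si](C(C)C)(C(C)C)C(C)C)[C@H]3[C@@H]2[C@H]1O[C@@H]3CO | intermediate
29 | C8 primary triflate | C=CC[C@H](OC(C)=O)[C@@]1(C)OC[C@@H](C)[C@H]2C[C@H](C)[C@H](O[Si](C(C)C)(C(C)C)C(C)C)[C@H]3[C@@H]2[C@H]1O[C@@H]3COS(=O)(=O)C(F)(F)F | intermediate
30 | allylsilane diene: C9 carries CH2C(=CH2)CH2SiMe3, C4 carries allyl | C=CC[C@H](OC(C)=O)[C@@]1(C)OC[C@@H](C)[C@H]2C[C@H](C)[C@H](O[Si](C(C)C)(C(C)C)C(C)C)[C@H]3[C@@H]2[C@H]1O[C@@H]3CC(=C)C[Si](C)(C)C | intermediate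
31 | tetracyclic oxonene with endocyclic C6=C7 and 7-(trimethylsilylmethyl) group | C[Si](C)(C)C/C1=C/C[C@H](OC(C)=O)[C@@]2(C)OC[C@@H](C)[C@H]3C[C@H](C)[C@H](O[Si](C(C)C)(C(C)C)C(C)C)[C@H]4[C@@H]3[C@H]2O[C@@H]4C1 | intermediate
32 | 7-methylene tetracycle, 4-OAc, 11-OTIPS | C=C1CC[C@H](OC(C)=O)[C@@]2(C)OC[C@@H](C)[C@H]3C[C@H](C)[C@H](O[Si](C(C)C)(C(C)C)C(C)C)[C@H]4[C@@H]3[C@H]2O[C@@H]4C1 | intermediate
33 | C11 alcohol | C=C1CC[C@H](OC(C)=O)[C@@]2(C)OC[C@@H](C)[C@H]3C[C@H](C)[C@H](O)[C@H]4[C@@H]3[C@H]2O[C@@H]4C1 | intermediate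
34 | (R)-2-hydroxyoctanoic acid | OC(=O)[C@H](O)CCCCCC | starting material
35 | tert-butyldimethylsilyl (R)-2-(TBS-oxy)octanoate | CC(C)(C)[Si](C)(C)OC(=O)[C@H](O[Si](C)(C)C(C)(C)C)CCCCCC | intermediate
36 | (R)-2-(TBS-oxy)octanoic acid | OC(=O)[C@H](O[Si](C)(C)C(C)(C)C)CCCCCC | intermediate
37 | mixed anhydride of 36 with 2,4,6-trichlorobenzoic acid | O=C(OC(=O)[C@H](O[Si](C)(C)C(C)(C)C)CCCCCC)c1c(Cl)cc(Cl)cc1Cl | intermediate
38 | O-silylated target | C=C1CC[C@H](OC(C)=O)[C@@]2(C)OC[C@@H](C)[C@H]3C[C@H](C)[C@H](OC(=O)[C@H](O[Si](C)(C)C(C)(C)C)CCCCCC)[C@H]4[C@@H]3[C@H]2O[C@@H]4C1 | intermediate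
39 | target CNP0132024.3, (1R,2R,3R,4S,9R,10S,11S,12S,14R,15S) with (R)-2-hydroxyoctanoate at O11 | C=C1CC[C@H](OC(C)=O)[C@@]2(C)OC[C@@H](C)[C@H]3C[C@H](C)[C@H](OC(=O)[C@H](O)CCCCCC)[C@H]4[C@@H]3[C@H]2O[C@@H]4C1 | target

Total step count: 31. Longest linear sequence: 28 steps (1, 3–11, 13–28, 30, 31, from compound 1).

Steps most likely to fail

Step 17. The secondary C15 may migrate in competition with the β-oxygenated quaternary C3, which would insert the oxygen on the wrong side of C16. The fallback sets out from 19, in which C15 still carries the phenylsulfonyl group and therefore cannot migrate. Oxidation of 19 with buffered CF3CO3H should give the α-sulfonyl oxepanone F1. Reductive desulfonylation of F1 with SmI2 in THF/DMPU with methanol at –78 °C should return to the route at 21. C15 is then set by protonation of the lactone enolate, again expected from the face opposite the C4 arm, and has to be checked at that stage.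

Step 26. Ring closure onto the hindered 1,1-disubstituted allylsilane alkene may be slow, so that intermolecular metathesis and loss of silicon compete. The fallback sets out from 28 and forms the C6–C7 bond by an intramolecular B-alkyl Suzuki coupling. Triflate 29 is coupled with 1-(trimethylsilyl)vinylmagnesium bromide and CuI to give the vinylsilane F2. Iododesilylation with N-iodosuccinimide in hexafluoroisopropanol, which is much faster for a vinylsilane than for a terminal alkene, gives the 2-iodoalkene F3. Hydroboration of the allyl terminus with 9-BBN gives the alkylborane F4, and PdCl2(dppf), AsPh3 and Cs2CO3 in DMF/THF/H2O at high dilution close the ring. This gives the exocyclic methylene directly and returns to the route at 32.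

Step 10. The lithiated sulfone may act as a base at C13 (deconjugation and shift of the double bond into the lactone ring) or add to the lactone carbonyl in place of conjugate addition. The fallback sets out from 11 and uses a non-basic cuprate. Vinylmagnesium bromide with CuI and Me3SiCl should give the C14 vinyl lactone F5 with the same facial course. Ozonolysis with NaBH4 work-up gives the primary alcohol F6, and PhSSPh with Bu3P gives the phenyl sulfide F7. Oxidation with H2O2 and (NH4)6Mo7O24 returns to the route at 12.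

Further compounds

F1 | step 17 | α-sulfonyl oxepan-2-one (C15 carries CH3 and SO2Ph) | c1ccccc1COC[C@@]1(C)OC(=O)C(C)(S(=O)(=O)c4ccccc4)[C@H]2C[C@H](C)[C@H](O[Si](C(C)C)(C(C)C)C(C)C)[C@H]3[C@@H]2[C@H]1O[C@@H]3CO[Si](C)(C)C(C)(C)C
F2 | step 26 | vinylsilane: C9 carries CH2C(SiMe3)=CH2 | C=CC[C@H](OC(C)=O)[C@@]1(C)OC[C@@H](C)[C@H]2C[C@H](C)[C@H](O[Si](C(C)C)(C(C)C)C(C)C)[C@H]3[C@@H]2[C@H]1O[C@@H]3CC(=C)[Si](C)(C)C
F3 | step 26 | 2-iodoalkene: C9 carries CH2C(I)=CH2 | C=CC[C@H](OC(C)=O)[C@@]1(C)OC[C@@H](C)[C@H]2C[C@H](C)[C@H](O[Si](C(C)C)(C(C)C)C(C)C)[C@H]3[C@@H]2[C@H]1O[C@@H]3CC(I)=C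
F4 | step 26 | B-alkyl-9-borabicyclo[3.3.1]nonane at C6 | C1CC2CCCC(C1)B2CCC[C@H](OC(C)=O)[C@@]1(C)OC[C@@H](C)[C@H]2C[C@H](C)[C@H](O[Si](C(C)C)(C(C)C)C(C)C)[C@H]3[C@@H]2[C@H]1O[C@@H]3CC(I)=C
F5 | step 10 | C14 vinyl lactone | O=C1O[C@H](CO[Si](C)(C)C(C)(C)C)[C@H]2[C@@H](O[Si](C(C)C)(C(C)C)C(C)C)[C@@H](C)C[C@H](C=C)[C@@H]12
F6 | step 10 | C14 hydroxymethyl lactone | O=C1O[C@H](CO[Si](C)(C)C(C)(C)C)[C@H]2[C@@H](O[Si](C(C)C)(C(C)C)C(C)C)[C@@H](C)C[C@H](CO)[C@@H]12
F7 | step 10 | C14 (phenylthio)methyl lactone | O=C1O[C@H](CO[Si](C)(C)C(C)(C)C)[C@H]2[C@@H](O[Si](C(C)C)(C(C)C)C(C)C)[C@@H](C)C[C@H](CSc3ccccc3)[C@@H]12
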